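The readings stem from a simulated flask for substances that don't exist.

Late in the dosing both earlier runs still climb, but little: from 4.00 min to 5.00 min starting material goes from 22.4% to 23.0% of the charge in Friday's run and from 21.0% to 22.9% in Tuesday's, although those runs held 10 mM and 22 mM.

| flask | starting material | acid | scavenger | protic impurity | remark | time |
|---|---|---|---|---|---|---|
| Friday's | 10 mM (fed, over 6.0 min) | 0.45 mM | 4.5 mM | 3 mM | run made earlier |  |
| Tuesday's | 22 mM (fed, over 6.0 min) | 0.45 mM | 4.5 mM | 3 mM | run made earlier |  |
| flask | 15 mM (fed, over 6.0 min) | 0.450 mM | 4.50 mM | 3.00 mM |  | 6.0 min |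

| run | time / min | starting material / % | target / % |
|---|---|---|---|
| Friday's | 0.833 | 11.3 | 1.3 |
| Friday's | 1.50 | 15.4 | 4.7 |
| Friday's | 2.50 | 19.1 | 10.8 |
| Friday's | 3.00 | 20.7 | 13.5 |
| Friday's | 4.00 | 22.4 | 21.0 |
| Friday's | 5.00 | 23.0 | 28.3 |
| Tuesday's | 0.833 | 10.4 | 1.7 |
| Tuesday's | 1.50 | 14.2 | 5.0 |
| Tuesday's | 2.50 | 18.9 | 9.6 |
| Tuesday's | 3.00 | 20.4 | 13.2 |
| Tuesday's | 4.00 | 21.0 | 20.8 |
| Tuesday's | 5.00 | 22.9 | 28.5 |

(scatter of a reading: 0.3 percentage points)

- part of the starting material that has reacted at 6.0 min
- pH of the solution at 6.0 min

A share that nears a level means that feed and loss are coming to balance. We therefore take the last readings as close to that level, and their mean in reciprocal gives 4.36: this is the dosing number, the first-order loss constant divided by the feed rate in charges per minute, a Damköhler number. Time drops out. It says how many times over the flask can consume what is fed, and the charge does not appear in it, so we use it unchanged at 15 mM. The share left when dosing ends is then (1 − exp(−N))/N, or 22.7%, so we expect 77.3% reacted.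

Was one number enough? At 1.50 min it gives 15.2%, against readings of 15.4% and 14.2%. For the loss it serves. But it does not say where the loss goes: by 5.00 min Friday's run had lost 60.3% of the charge, and target was 28.3%.

The forecast gives 77% and pH 3.35: “The constant k suggests constant acid”.

    starting material + acid → weak acid + acid + target (k = 12.0 /M/s)
    starting material + protic impurity → quenched substrate (k = 0.750 /M/s)
    starting material → weak acid + target (k = 1.60 × 10⁻⁴ /s)
    weak acid ⇌ conjugate base + acid, settled at all times (K = 1.00 × 10⁻¹⁰ M)
    starting material + weak acid ⇌ idle adduct, settled at all times (K = 2900 /M)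
    weak acid + scavenger → scavenged by-product (k = 1.10 /M/s)

The flask gives 76.4% reacted and pH 3.35. Each setting, moved alone by one factor, shifts the reacted share in this order: acid (5.1 points), then protic impurity (0.73 points), then scavenger (0.21 points), then starting material (0.091 points). The dosing number also serves midway: N gives 20.3% left at 3.00 min, and the flask held 20.1%. For the neighbour with 0.11 mM of acid, we suppose the whole loss scales with acid: N becomes 1.07, which gives 38.6% reacted. That neighbour in fact reached 46.8%, with 53.2% of its starting material left.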